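**Plan**

The target is a (2S)-5,7-dimethoxyflavan whose C8 carries an (E)-styryl group with a 6-hydroxy-2,4-dimethoxy-3-methylphenyl ring (ring A); flavan numbering is used throughout.
Retrosynthesis cuts the stilbene C=C first (Horner–Wadsworth–Emmons) into a flavan-8-carbaldehyde and a ring A benzylphosphonate, then cuts C8–CHO and O1–C8a together, back to an open-chain (S)-bromoaryl propanol.
What allows this: in ring B, C8a (bearing O1) and C8 (bearing the carbon substituent) are adjacent and the C7 methoxy flanks C8, the pattern left when an alkoxide adds to a 3-methoxyaryne (oxygen on the far carbon, carbanion beside the methoxy).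
Forward: formylation of 1-bromo-3,5-dimethoxybenzene, Claisen–Schmidt condensation with acetophenone and tandem transfer hydrogenation give the propanol; the pyran ring, the only ring made, closes through the aryne and the C8 anion is formylated in the same flask.
Ring A comes from 2,6-dimethoxytoluene (C–H borylation/oxidation, allylation, formylation, reduction, phosphonate); the olefination joins the halves and a neutral deallylation frees the phenol.
Stereochemistry: C2 (S) is set by ruthenium-catalysed asymmetric transfer hydrogenation of the aryl ketone with the (S,S)-TsDPEN ligand and is not touched afterwards; the E-alkene comes from the phosphonate olefination.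

Key step: step 4

**Route**

Step 1
Reactants: 1 1-bromo-3,5-dimethoxybenzene
Product: 2 2-bromo-4,6-dimethoxybenzaldehyde
Conditions: POCl3, DMF, 0 → 90 °C; then ice/H2O
Reagents that add atoms: N,N-dimethylformamide CN(C)C=O (formyl carbon); water O (carbonyl oxygen)
Why: Vilsmeier–Haack formylation, in which the chloroiminium ion attacks the position ortho to bromine that is para to one methoxy and ortho to the other, the usual outcome for this arene, and the minor 4-bromo-2,6-dimethoxy isomer should be removable by crystallisation.

Step 2
Reactants: 2 2-bromo-4,6-dimethoxybenzaldehyde; 3 acetophenone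
Product: 4 (E)-3-(2-bromo-4,6-dimethoxyphenyl)-1-phenylprop-2-en-1-one
Conditions: aq. NaOH, EtOH, rt
Reagents that add atoms: none
Why: Claisen–Schmidt condensation of a non-enolisable aldehyde with the acetophenone enolate, where E1cB dehydration of the aldol gives the conjugated E-enone.

Step 3
Reactants: 4 (E)-3-(2-bromo-4,6-dimethoxyphenyl)-1-phenylprop-2-en-1-one
Product: 6 (S)-3-(2-bromo-4,6-dimethoxyphenyl)-1-phenylpropan-1-ol, via saturated ketone 5 (not isolated)
Conditions: RuCl[(S,S)-TsDPEN](p-cymene) (2 mol %), HCO2H/Et3N (5:2), DMF, 40 °C
Reagents that add atoms: none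
Why: Noyori–Ikariya asymmetric transfer hydrogenation used in tandem fashion: the ruthenium hydride first reduces the chalcone C=C by conjugate hydride delivery to give ketone 5 and then reduces the aryl ketone through the six-membered outer-sphere transition state of the (S,S)-TsDPEN catalyst, which delivers hydride to the face that makes the carbinol S (the same sense as acetophenone to (S)-1-phenylethanol, phenyl ranking above the alkyl chain), while the aryl bromide is inert.

Step 4
Reactants: 6 (S)-3-(2-bromo-4,6-dimethoxyphenyl)-1-phenylpropan-1-ol
Product: 9 (S)-5,7-dimethoxy-2-phenylchromane-8-carbaldehyde, via aryne lithium alkoxide 7 (not isolated), via 8-lithioflavan 8 (not isolated)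
Conditions: LiTMP (2.3 equiv, from n-BuLi and 2,2,6,6-tetramethylpiperidine), THF, −78 → −10 °C; then DMF, −78 °C → rt; H2O
Reagents that add atoms: n-butyllithium [Li]CCCC (lithium of 7 and 8 only); N,N-dimethylformamide CN(C)C=O (formyl group of 9)
Why: The first equivalent of LiTMP gives the lithium alkoxide and the second removes the ring hydrogen flanked by bromine and methoxy (future C8), and loss of LiBr on warming gives aryne 7 across the future C8–C8a bond. The tethered alkoxide adds to C8a, forming O1–C8a and closing the pyran ring in a 6-exo-dig mode; the three-atom tether cannot reach C8, and this is also the electronically preferred direction for a 3-methoxyaryne because the negative charge develops at C8 beside the C7 methoxy group. Aryllithium 8 sits between two oxygen substituents, so it should resist proton return from tetramethylpiperidine and be captured by DMF, giving the C8–CHO bond after hydrolysis. The closest known reaction type is the lithium amide-induced aryne cyclisation of haloarenes carrying a tethered alkoxide or amide (chromans, indolines), including variants in which the resulting aryllithium is quenched with an electrophile. No stereocentre is formed, and C2, which takes part in no bond change, keeps its S configuration. The selectivity needed is metalation at the hydrogen next to bromine and not at the one between the two methoxy groups: metalation there is reversible through the amine whereas metalation next to bromine is drained irreversibly by bromide loss, and keeping the base near two equivalents avoids a second metalation at C6 of the product.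

Step 5
Reactants: 10 2,6-dimethoxytoluene
Product: 12 3,5-dimethoxy-4-methylphenol, via aryl pinacol boronate 11 (not isolated)
Conditions: [Ir(OMe)(cod)]2 (1.5 mol %), dtbpy (3 mol %), B2pin2, THF, 80 °C; then aq. NaOH, 30% H2O2, 0 °C → rt
Reagents that add atoms: bis(pinacolato)diboron CC1(C)OB(OC1(C)C)B1OC(C)(C)C(C)(C)O1 (boryl group of 11 only); hydrogen peroxide OO (phenol oxygen of 12)
Why: Iridium-catalysed aromatic C–H borylation under steric control takes the only ring position without an ortho substituent (para to the methyl group), and oxidation of the C–B bond of 11 in the same flask gives the symmetric phenol (one-pot borylation/oxidation).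

Step 6
Reactants: 12 3,5-dimethoxy-4-methylphenol
Product: 13 5-(allyloxy)-1,3-dimethoxy-2-methylbenzene
Conditions: allyl bromide, K2CO3, acetone, reflux
Reagents that add atoms: allyl bromide C=CCBr
Why: Williamson ether synthesis of the phenoxide with a reactive allylic halide, chosen so that the phenol can later be freed without acid.

Step 7
Reactants: 13 5-(allyloxy)-1,3-dimethoxy-2-methylbenzene
Product: 14 6-(allyloxy)-2,4-dimethoxy-3-methylbenzaldehyde
Conditions: POCl3, DMF, 0 °C → rt; then ice/H2O
Reagents that add atoms: N,N-dimethylformamide CN(C)C=O (formyl carbon); water O (carbonyl oxygen)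
Why: Vilsmeier–Haack formylation of a phloroglucinol-type triether whose two free ring positions are equivalent by symmetry, so a single aldehyde should result, and the allyl ether tolerates the conditions.

Step 8
Reactants: 14 6-(allyloxy)-2,4-dimethoxy-3-methylbenzaldehyde
Product: 15 [6-(allyloxy)-2,4-dimethoxy-3-methylphenyl]methanol
Conditions: NaBH4, MeOH, 0 °C
Reagents that add atoms: none
Why: Borohydride reduction of an aryl aldehyde, which leaves the allyl and methyl ethers untouched.

Step 9
Reactants: 15 [6-(allyloxy)-2,4-dimethoxy-3-methylphenyl]methanol
Product: 16 diethyl [6-(allyloxy)-2,4-dimethoxy-3-methylbenzyl]phosphonate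
Conditions: P(OEt)3, ZnI2, THF, reflux
Reagents that add atoms: triethyl phosphite CCOP(OCC)OCC
Why: Zinc iodide-mediated Michaelis–Arbuzov-type conversion of a benzylic alcohol, in which transesterification to the benzyl phosphite and ionisation–recombination are favoured by the electron-rich ring and excess phosphite should outcompete self-alkylation at the one free ring position, avoiding an unstable benzylic halide.

Step 10
Reactants: 16 diethyl [6-(allyloxy)-2,4-dimethoxy-3-methylbenzyl]phosphonate; 9 (S)-5,7-dimethoxy-2-phenylchromane-8-carbaldehyde
Product: 17 (S,E)-8-{2-[6-(allyloxy)-2,4-dimethoxy-3-methylphenyl]vinyl}-5,7-dimethoxy-2-phenylchromane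
Conditions: NaH, 15-crown-5 (cat.), THF, 0 °C → rt
Reagents that add atoms: none
Why: Horner–Wadsworth–Emmons olefination, in which the benzylic phosphonate carbanion is nucleophilic enough for the non-enolisable, di-ortho-substituted aldehyde and reversible addition followed by syn elimination should give the E-stilbene, with C2 remote and unaffected.

Step 11
Reactants: 17 (S,E)-8-{2-[6-(allyloxy)-2,4-dimethoxy-3-methylphenyl]vinyl}-5,7-dimethoxy-2-phenylchromane
Product: 18 2-{(E)-2-[(2S)-5,7-dimethoxy-2-phenylchroman-8-yl]vinyl}-3,5-dimethoxy-4-methylphenol
Conditions: Pd(PPh3)4 (5 mol %), morpholine, THF, rt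
Reagents that add atoms: none
Why: Deallylation of an aryl allyl ether by zerovalent palladium (Tsuji–Trost type), in which ionisation to the allylpalladium complex expels the phenoxide and morpholine captures the allyl group under neutral conditions that spare the electron-rich stilbene, the methyl ethers and the benzylic C2–O bond.

**Compound list**

1 | 1-bromo-3,5-dimethoxybenzene | COc1cc(Br)cc(OC)c1 | starting material
2 | 2-bromo-4,6-dimethoxybenzaldehyde | COc1cc(OC)c(C=O)c(Br)c1 | intermediate
3 | acetophenone | CC(=O)c1ccccc1 | starting material
4 | (E)-3-(2-bromo-4,6-dimethoxyphenyl)-1-phenylprop-2-en-1-one | COc1cc(OC)c(/C=C/C(=O)c2ccccc2)c(Br)c1 | intermediate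
5 | 3-(2-bromo-4,6-dimethoxyphenyl)-1-phenylpropan-1-one (saturated ketone, formed in the flask) | COc1cc(OC)c(CCC(=O)c2ccccc2)c(Br)c1 | intermediate
6 | (S)-3-(2-bromo-4,6-dimethoxyphenyl)-1-phenylpropan-1-ol | COc1cc(OC)c(CC[C@H](O)c2ccccc2)c(Br)c1 | intermediate
7 | lithium (S)-3-(2,4-dimethoxy-5,6-didehydrophenyl)-1-phenylpropan-1-olate (aryne lithium alkoxide, formed in the flask) | COC1=CC(OC)=C(CC[C@H](O[Li])c2ccccc2)C#C1 | intermediate
8 | (S)-8-lithio-5,7-dimethoxy-2-phenylchromane (8-lithioflavan, formed in the flask) | COc1cc(OC)c2c(c1[Li])O[C@H](c1ccccc1)CC2 | intermediate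
9 | (S)-5,7-dimethoxy-2-phenylchromane-8-carbaldehyde | COc1cc(OC)c2c(c1C=O)O[C@H](c1ccccc1)CC2 | intermediate
10 | 2,6-dimethoxytoluene | COc1cccc(OC)c1C | starting material
11 | 2-(3,5-dimethoxy-4-methylphenyl)-4,4,5,5-tetramethyl-1,3,2-dioxaborolane (aryl pinacol boronate, formed in the flask) | COc1cc(B2OC(C)(C)C(C)(C)O2)cc(OC)c1C | intermediate
12 | 3,5-dimethoxy-4-methylphenol | COc1cc(O)cc(OC)c1C | intermediate
13 | 5-(allyloxy)-1,3-dimethoxy-2-methylbenzene | C=CCOc1cc(OC)c(C)c(OC)c1 | intermediate
14 | 6-(allyloxy)-2,4-dimethoxy-3-methylbenzaldehyde | C=CCOc1cc(OC)c(C)c(OC)c1C=O | intermediate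
15 | [6-(allyloxy)-2,4-dimethoxy-3-methylphenyl]methanol | C=CCOc1cc(OC)c(C)c(OC)c1CO | intermediate
16 | diethyl [6-(allyloxy)-2,4-dimethoxy-3-methylbenzyl]phosphonate | C=CCOc1cc(OC)c(C)c(OC)c1CP(=O)(OCC)OCC | intermediate
17 | (S,E)-8-{2-[6-(allyloxy)-2,4-dimethoxy-3-methylphenyl]vinyl}-5,7-dimethoxy-2-phenylchromane | C=CCOc1cc(OC)c(C)c(OC)c1/C=C/c1c(OC)cc(OC)c2c1O[C@H](c1ccccc1)CC2 | intermediate
18 | 2-{(E)-2-[(2S)-5,7-dimethoxy-2-phenylchroman-8-yl]vinyl}-3,5-dimethoxy-4-methylphenol | COc1cc(O)c(/C=C/c2c(OC)cc(OC)c3c2O[C@H](c2ccccc2)CC3)c(OC)c1C | target

**Step count**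

Total steps: 11. Longest linear sequence: 7 steps (steps 5 to 11, from 10 to 18); the flavan branch needs 6 steps (steps 1 to 4, then 10 and 11).

**Steps most likely to fail**

Step 4. The base may be tied up in reversible metalation between the two methoxy groups so that aryne formation stalls. The aryne may be reduced by hydride transfer from the benzylic alkoxide. The C8 anion may pick up a proton before DMF arrives, so that ring closure occurs without formylation. The fallback sets out from 6 and separates the two bond formations. Palladium-catalysed intramolecular C–O coupling (Pd(OAc)2, 2-(di-tert-butylphosphino)-1,1′-binaphthyl, Cs2CO3, toluene, 80 °C) leaves the carbinol configuration unchanged and should give (S)-5,7-dimethoxy-2-phenylchromane F1. Bromination with NBS in CH2Cl2 at low temperature is expected to favour C8, as in related 5,7-dialkoxyflavans, and should give (S)-8-bromo-5,7-dimethoxy-2-phenylchromane F2. Bromine–lithium exchange (n-BuLi, THF, −78 °C) then produces aryllithium 8, and DMF returns the route to 9.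

Step 3. Direct carbonyl reduction of the hindered, electron-rich enone may run ahead of conjugate reduction and leave allylic alcohol, or the sequence may stall at the saturated ketone; a sluggish second reduction could also erode the enantioselectivity. The fallback sets out from 4 and splits the step in two. Copper hydride conjugate reduction ([(Ph3P)CuH]6 cat., polymethylhydrosiloxane, toluene, rt) should give ketone 5, now isolated. Corey–Bakshi–Shibata reduction ((R)-2-methyl-CBS-oxazaborolidine cat., BH3·SMe2, THF, −20 °C) should then return the route to 6 with the S configuration. No compound outside the list is needed (F0).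

Step 10. Addition of the hindered phosphonate anion to the di-ortho-substituted, electron-rich aldehyde may be slow and leave the coupling incomplete; the same fallback also covers self-alkylation of the benzylic cation during step 9. It sets out from 15 and 9. PPh3·HBr in MeCN should give [6-(allyloxy)-2,4-dimethoxy-3-methylbenzyl]triphenylphosphonium bromide F3. Wittig reaction of its ylide (NaHMDS, THF, −78 °C → rt) with 9 should give the alkene as a mixture of 17 and (S,Z)-8-{2-[6-(allyloxy)-2,4-dimethoxy-3-methylphenyl]vinyl}-5,7-dimethoxy-2-phenylchromane F4. Iodine-catalysed equilibration (cat. I2, heptane, visible light, rt), done while the phenol is still protected, should convert F4 into 17, where the route is rejoined.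

**Further compounds**

F1 | step 4 | (S)-5,7-dimethoxy-2-phenylchromane | COc1cc(OC)c2c(c1)O[C@H](c1ccccc1)CC2
F2 | step 4 | (S)-8-bromo-5,7-dimethoxy-2-phenylchromane | COc1cc(OC)c2c(c1Br)O[C@H](c1ccccc1)CC2
F0 | step 3 | none | none
F3 | step 10 | [6-(allyloxy)-2,4-dimethoxy-3-methylbenzyl]triphenylphosphonium bromide | C=CCOc1cc(OC)c(C)c(OC)c1C[P+](c1ccccc1)(c1ccccc1)c1ccccc1.[Br-]
F4 | step 10 | (S,Z)-8-{2-[6-(allyloxy)-2,4-dimethoxy-3-methylphenyl]vinyl}-5,7-dimethoxy-2-phenylchromane | C=CCOc1cc(OC)c(C)c(OC)c1/C=C\c1c(OC)cc(OC)c2c1O[C@H](c1ccccc1)CC2
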